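## The problem

Target **35** carries three guaiacyl-type arenes on two saturated oxygen heterocycles. Ring B is the benzene ring of a 7′-methoxy-2′,3′-dihydrobenzofuran (O1′, C2′ bearing ring C, C3′ bearing CH2OH). At C5′ it carries an oxolane (O1, C2 attached to ring B, C3 bearing CH2OH, C4 bearing OH and the ring-A benzyl group, C5).

The five stereocentres form two sets that cannot control each other across the benzene ring: C2′/C3′ (2′R,3′R, aryl and CH2OH cis) and C2/C3/C4 (2R,3R,4S). In the oxolane the aryl group, the CH2OH arm and the benzyl group all lie on one face, and the tertiary hydroxyl on the other.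

C3 is the only centre close enough to direct C4, but it directs an external reagent the wrong way. A benzyl nucleophile adding to a C4 ketone would enter anti to the C3 arm and give the C4 epimer.

Both heterocycles are the less stable cis isomers and are benzylic ethers para to an oxygen substituent. Acids ionise C2–O1 or C2′–O1′ and re-close them trans. C3 epimerises (or loses its β-alkoxy group) once C4 is a ketone, and the electron-rich arenes and free phenols are sensitive to oxidants. The last stages must therefore run under neutral conditions.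

The enabling feature is that the oxygen of the C3 hydroxymethyl arm sits three atoms from C4. If the ring-A benzylic carbon is bound to that oxygen as an ether, its hydrogen is δ to a C4 carbonyl. Photochemical hydrogen transfer and biradical closure then form the C4–benzyl bond inside a dioxabicyclo[3.3.0]octane, which can only be cis-fused. The price is one benzylic C–O bond that must later be cut selectively among three.

## Retrosynthesis

Abbreviations used in names: ArA = 4-(benzyloxy)-3-methoxyphenyl; ArB = 2-(benzyloxy)-5-(1,3-dioxolan-2-yl)-3-methoxyphenyl; ArC = 3-methoxy-4-[(triisopropylsilyl)oxy]phenyl; DBF = (2R,3R)-3-{[(tert-butyldimethylsilyl)oxy]methyl}-7-methoxy-2-ArC-2,3-dihydro-1-benzofuran-5-yl.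

**35 ⇒ 34 ⇒ 33.** The two silyl ethers of **34** are the last protecting groups. In **34** the benzylic carbon of ring A is re-joined to the oxygen of the C3 arm, which gives the 1-hydroxy-furofuran **33**. Forward, hydrogen must cleave only that exo benzylic C–O bond. Ring A is therefore carried as a benzyl ether: its phenol is freed first under the same conditions and activates its own benzylic position, while ring C stays silylated and the C2–O1 bond has no free para-phenol.

**33 ⇒ 32.** The C4–C(benzylic) bond is cut, leaving the 2,3-cis oxolan-4-one **32** with a ring-A benzyloxymethyl group at C3. The alternative, adding a benzyl metal to this ketone, fails on facial selectivity. The intramolecular photocyclisation turns the existing C3 centre into the controller of C4 and needs nothing from the forward reaction beyond hydrogen transfer outrunning alpha-cleavage.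

**32 ⇒ 30 ⇒ 28.** The ketone is masked as the exocyclic alkene **30**, so the epimerisable β-alkoxy ketone exists only just before irradiation. **30** is opened at O1–C5 to the diol **28**, whose primary allylic alcohol can be activated in the presence of the secondary benzylic one.

**28 ⇒ 17 + 25.** Cutting C2–C3 gives aldehyde **17** and the 2,3-disubstituted allylboronate **25**. This removes both oxolane stereocentres in one step and divides the molecule roughly in half. Forward, a boronate with the γ-substituent cis to CH2B must give the syn adduct, and a chiral phosphoric acid must choose the aldehyde face, because the stereocentres of **17** are too remote to help.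

**25 ⇒ 24 ⇒ 21 + 23; 21 ⇒ 19 ⇒ 18.** The CH2–B carbon is attached to the alkenyl iodide **24** by cross-coupling with retention. **24** is the ether of chloride **23** (from alcohol **22**) and the (Z)-iodo alcohol **21**. The geometry of **21** comes from hydroxyl-directed trans-hydroalumination and iodination of mono-silylated butynediol **19**, made from **18**.

**17 ⇒ 16 ⇒ 15.** After unmasking the aldehyde from acetal **16**, the O1′–C2′ bond is cut to the phenol **15**. Closing this bond by SN2 displacement at the carbinol turns a syn-aldol relationship into the cis ring. An acid-promoted closure would give the trans ring.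

**15 ⇒ 14 ⇒ 13 ⇒ 12 ⇒ 8 + 10.** Debenzylation, silylation and reductive removal of the auxiliary lead back to the Evans syn-aldol adduct **12**. It forms C2′–C3′ from imide **8** and aldehyde **10** (from vanillin **9**) with both centres set by the auxiliary **6**.

**8 ⇒ 5 ⇒ 4 ⇒ 3 ⇒ 2 ⇒ 1.** The arylacetic acid **5** comes from ester **4**, made by joining an acetate unit to the iodine-bearing carbon of **3**. That carbon is C3a′, next to the phenol oxygen that becomes O1′. **3** is 5-iodovanillin **1** with the phenol benzylated (**2**) and the aldehyde, the future C2 of the oxolane, masked as a dioxolane.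

## Roads not taken

**Alternative 1:** The oxolane would be cut so that C4 is carried in a small γ-lactone, 4-[(4-hydroxy-3-methoxyphenyl)methyl]-4-(triethylsilyloxy)oxolan-2-one A2. The lactone carbonyl is the future C2 and its α-methylene the future C3. A2 would come from the prochiral cyclobutanone 3-[(4-hydroxy-3-methoxyphenyl)methyl]-3-(triethylsilyloxy)cyclobutan-1-one A1 by a flavin- and NADPH-dependent Baeyer–Villiger monooxygenase of the cyclohexanone monooxygenase type, which inserts oxygen next to one of the two enantiotopic methylenes.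

- Merits: it fixes the absolute configuration of the quaternary C4 catalytically, first, on a small molecule and independently of every other centre. It needs no photochemistry and no selective hydrogenolysis. In these respects it is better than the chosen plan.
- Weak points: the enzyme must distinguish a benzyl from a silyloxy group on a quaternary carbon remote from the reacting carbonyl, a substitution pattern with little support. Hydroxymethylation of the lactone enolate must then place the C3 arm cis to benzyl when the two C4 substituents differ little in size, and the β-silyloxy enolate can eliminate. C2 has finally to be arylated and the lactol reduced with a silane and a Lewis acid, conditions under which the cis-dihydrobenzofuran and the 2,3-cis benzylic ether can ionise.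
- Comparison: the chosen plan sets C2 and C3 in one catalyst-controlled step and obtains C4 by ring geometry rather than by a close facial preference, and its late steps are neutral.

**Alternative 2:** The C2′–C3′ bond of the dihydrobenzofuran would be formed by carbenoid C–H insertion. Rh2(S-PTTL)4 (dirhodium tetrakis[N-phthaloyl-(S)-tert-leucinate], divalent rhodium; its enantiomer if the sense requires) would decompose the aryldiazoacetate methyl 2-[5-bromo-3-methoxy-2-({3-methoxy-4-[(tert-butyldimethylsilyl)oxy]phenyl}methoxy)phenyl]-2-diazoacetate A3. The carbenoid carbon inserts into the adjacent O–CH2–aryl bond to give methyl cis-5-bromo-7-methoxy-2-(3-methoxy-4-silyloxyphenyl)-2,3-dihydrobenzofuran-3-carboxylate A4.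

- Merits: the step is catalytic, gives the kinetically favoured cis ring directly and reaches the dihydrobenzofuran in roughly two to three fewer steps than the auxiliary aldol and Mitsunobu sequence used here. For that half of the molecule it is the better method.
- Weak points: the cis ester A4 epimerises at C3′ very easily and must be reduced at once. As a strategy, the step solves the half of the problem for which standard answers exist and leaves the oxolane, with the quaternary C4 cis to two neighbours, untouched.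
- Comparison: the chosen plan spends its key step on C4 and accepts a longer but stereospecific route to the dihydrobenzofuran. The insertion is kept in reserve as the fallback for the ring closure of step 11.

**Alternative 3:** The whole C2–C5 skeleton would be assembled on an alkyne. CuI (monovalent copper) would catalyse addition of (isopropoxydimethylsilyl)methylmagnesium chloride across the alkoxide of the propargylic alcohol (1S)-1-(dihydrobenzofuranyl)-4-(ring-A aryl)but-2-yn-1-ol A5. Capture of the alkenylmagnesium by CO2 and lactonisation give the butenolide 3-(ring-A benzyl)-4-(silylmethyl)-5-(dihydrobenzofuranyl)furan-2(5H)-one A6.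

- Merits: one operation forms three bonds and puts every carbon of the oxolane and both side arms in place, with C2 set beforehand by asymmetric alkynylation. In convergence and skeletal bond count it is better than the chosen plan.
- Weak points: C3 and C4 must then be created on a tetrasubstituted butenolide by substrate control. That means hydrogenation of a hindered alkene next to an allylic, benzylic lactone C–O bond that is itself prone to hydrogenolysis, enolate hydroxylation at the benzyl-bearing carbon, Tamao oxidation, and reduction of the lactone carbonyl to CH2 with Lewis acid and silane next to the acid-sensitive cis rings.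
- Comparison: the chosen plan is longer in carbon–carbon bond construction but has fewer and safer stereochemical events, C3 and C4 never depend on the facial bias of a crowded alkene, and no strong acid is used after the cis rings exist.

Key step: step 21

## Route

Assumption: (R)-TRIP is taken to direct the allyl group to the Re face of the aryl aldehyde, as with simple aryl aldehydes; if the sense proved opposite, the enantiomeric acid would be used unchanged otherwise.

Numbering in the text: oxolane O1, C2 (aryl), C3 (CH2O arm), C4, C5, also for open-chain precursors; dihydrobenzofuran atoms carry primes.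

Step 1
Reactants: 1 5-iodovanillin (4-hydroxy-3-iodo-5-methoxybenzaldehyde)
Product: 2 4-(benzyloxy)-3-iodo-5-methoxybenzaldehyde
Conditions: BnBr, K2CO3, DMF, rt
Reagents that add atoms: benzyl bromide, BrCc1ccccc1
Why: Williamson etherification of an acidic, para-formyl phenol; the benzyl group masks the future O1′ until the ring closure.

Step 2
Reactants: 2 4-(benzyloxy)-3-iodo-5-methoxybenzaldehyde
Product: 3 2-[4-(benzyloxy)-3-iodo-5-methoxyphenyl]-1,3-dioxolane
Conditions: ethane-1,2-diol, p-TsOH (cat.), toluene, reflux, Dean–Stark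
Reagents that add atoms: ethane-1,2-diol, OCCO
Why: Acid-catalysed acetalisation with azeotropic removal of water; the aldehyde must be masked before zinc and boron enolates are used.

Step 3
Reactants: 3 2-[4-(benzyloxy)-3-iodo-5-methoxyphenyl]-1,3-dioxolane
Product: 4 ethyl 2-[2-(benzyloxy)-5-(1,3-dioxolan-2-yl)-3-methoxyphenyl]acetate
Conditions: BrCH2CO2Et, Zn dust, THF (gives BrZnCH2CO2Et); then 3, Pd2(dba)3 (1 mol%), XPhos, THF, 50 °C
Reagents that add atoms: ethyl bromoacetate, CCOC(=O)CBr
Why: Negishi-type α-arylation of an ester with a Reformatsky reagent under zerovalent palladium catalysis; the near-neutral zinc enolate tolerates the acetal and the benzyl ether, and the aryl iodide is the only site for oxidative addition.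

Step 4
Reactants: 4 ethyl 2-[2-(benzyloxy)-5-(1,3-dioxolan-2-yl)-3-methoxyphenyl]acetate
Product: 5 2-[2-(benzyloxy)-5-(1,3-dioxolan-2-yl)-3-methoxyphenyl]acetic acid
Conditions: LiOH, THF–MeOH–H2O, rt; then aq. citric acid to pH 4
Reagents that add atoms: lithium hydroxide, [Li+].[OH-]
Why: Saponification; the mildly acidic work-up leaves the dioxolane intact.

Step 5
Reactants: 5 2-[2-(benzyloxy)-5-(1,3-dioxolan-2-yl)-3-methoxyphenyl]acetic acid; 6 (S)-4-benzyloxazolidin-2-one
Product: 8 (S)-4-benzyl-3-{2-[2-(benzyloxy)-5-(1,3-dioxolan-2-yl)-3-methoxyphenyl]acetyl}oxazolidin-2-one, via mixed pivalic anhydride 7 (not isolated)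
Conditions: PivCl, Et3N, THF, −20 °C; then LiCl, 6, rt
Reagents that add atoms: none
Why: N-Acylation of the Evans auxiliary through the mixed pivalic anhydride, which is attacked at the less hindered arylacetyl carbonyl.

Step 6
Reactants: 9 vanillin (4-hydroxy-3-methoxybenzaldehyde)
Product: 10 3-methoxy-4-[(triisopropylsilyl)oxy]benzaldehyde
Conditions: TIPSCl, imidazole, DMF, rt
Reagents that add atoms: chlorotri(propan-2-yl)silane, CC(C)[Si](Cl)(C(C)C)C(C)C
Why: Phenol silylation; the bulky aryl silyl ether survives hydride, alkoxide, ozone and hydrogen and is removed by fluoride at the end.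

Step 7
Reactants: 8 (S)-4-benzyl-3-{2-[2-(benzyloxy)-5-(1,3-dioxolan-2-yl)-3-methoxyphenyl]acetyl}oxazolidin-2-one; 10 3-methoxy-4-[(triisopropylsilyl)oxy]benzaldehyde
Product: 12 (S)-4-benzyl-3-[(2S,3S)-2-ArB-3-hydroxy-3-ArC-propanoyl]oxazolidin-2-one, via Z-boron enolate 11 (not isolated)
Conditions: Bu2BOTf, i-Pr2NEt, CH2Cl2, −78 → 0 °C; 10, −78 → 0 °C; then pH 7 buffer, MeOH, H2O2, 0 °C
Reagents that add atoms: none
Why: Evans syn-aldol reaction: the (Z)-dibutylboron enolate reacts through a closed Zimmerman–Traxler transition state on the enolate face opposite the auxiliary benzyl group. Future C3′ and the carbinol C2′ are set together as the syn (2S,3S) pair.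

Step 8
Reactants: 12 (S)-4-benzyl-3-[(2S,3S)-2-ArB-3-hydroxy-3-ArC-propanoyl]oxazolidin-2-one
Product: 13 (1S,2R)-2-ArB-1-ArC-propane-1,3-diol
Conditions: LiBH4, MeOH (1.1 equiv), THF, 0 °C
Reagents that add atoms: none
Why: Reductive cleavage of the N-acyloxazolidinone to the primary alcohol with recovery of the auxiliary; the low temperature and short contact should avoid retro-aldol loss of the α-aryl adduct.

Step 9
Reactants: 13 (1S,2R)-2-ArB-1-ArC-propane-1,3-diol
Product: 14 (1S,2R)-2-ArB-3-[(tert-butyldimethylsilyl)oxy]-1-ArC-propan-1-ol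
Conditions: TBSCl (1.05 equiv), imidazole, CH2Cl2, 0 °C
Reagents that add atoms: tert-butylchlorodimethylsilane, CC(C)(C)[Si](C)(C)Cl
Why: Selective silylation of the primary hydroxyl; this prevents the phenol from later closing onto the primary carbon instead of the carbinol.

Step 10
Reactants: 14 (1S,2R)-2-ArB-3-[(tert-butyldimethylsilyl)oxy]-1-ArC-propan-1-ol
Product: 15 (1S,2R)-3-[(tert-butyldimethylsilyl)oxy]-2-[5-(1,3-dioxolan-2-yl)-2-hydroxy-3-methoxyphenyl]-1-ArC-propan-1-ol
Conditions: H2 (1 atm), Pd/C (10% Pd on carbon), EtOAc, rt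
Reagents that add atoms: none
Why: Hydrogenolysis of the aryl benzyl ether, which is much faster than loss of the secondary benzylic hydroxyl in a neutral, non-protic solvent; silyl ethers and the dioxolane are inert.

Step 11
Reactants: 15 (1S,2R)-3-[(tert-butyldimethylsilyl)oxy]-2-[5-(1,3-dioxolan-2-yl)-2-hydroxy-3-methoxyphenyl]-1-ArC-propan-1-ol
Product: 16 2-(DBF)-1,3-dioxolane, i.e. 2-[(2R,3R)-3-{[(tert-butyldimethylsilyl)oxy]methyl}-7-methoxy-2-ArC-2,3-dihydro-1-benzofuran-5-yl]-1,3-dioxolane (2′,3′-cis)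
Conditions: PPh3, DIAD, THF, 0 °C → rt
Reagents that add atoms: none
Why: Intramolecular Mitsunobu etherification, 5-exo-tet: the phenoxide displaces the oxyphosphonium group with inversion at the carbinol carbon. This converts the syn-aldol relationship into the cis ring (2′R) without passing through a benzylic cation; C3′ is untouched.

Step 12
Reactants: 16 2-(DBF)-1,3-dioxolane
Product: 17 (2R,3R)-3-{[(tert-butyldimethylsilyl)oxy]methyl}-7-methoxy-2-ArC-2,3-dihydro-1-benzofuran-5-carbaldehyde (DBF–CHO)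
Conditions: PPTS (cat.), acetone–H2O, rt
Reagents that add atoms: water, O
Why: Mild acetal hydrolysis; the acetal carbon is para to the ring oxygen and ionises far more readily than the weakly basic aryl ether C2′–O1′, so the cis ring should survive.

Step 13
Reactants: 18 but-2-yne-1,4-diol
Product: 19 4-[(triethylsilyl)oxy]but-2-yn-1-ol
Conditions: NaH (1.0 equiv), THF, 0 °C; then TESCl (1.0 equiv)
Reagents that add atoms: chlorotriethylsilane, CC[Si](Cl)(CC)CC
Why: Monosilylation of a symmetrical diol through its sparingly soluble monosodium alkoxide.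

Step 14
Reactants: 19 4-[(triethylsilyl)oxy]but-2-yn-1-ol
Product: 21 (Z)-3-iodo-4-[(triethylsilyl)oxy]but-2-en-1-ol, via cyclic vinylalanate 20 (not isolated)
Conditions: NaAlH2(OCH2CH2OMe)2, THF, 0 °C → rt; then I2, THF, −78 °C
Reagents that add atoms: iodine, II
Why: Hydroxyl-directed trans-hydroalumination of the propargylic alcohol places hydrogen on the proximal and aluminium on the distal alkyne carbon in a five-membered alanate; iodinolysis with retention gives the (Z)-iodoalkene with iodine cis to CH2OH.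

Step 15
Reactants: 22 [4-(benzyloxy)-3-methoxyphenyl]methanol
Product: 23 1-(benzyloxy)-4-(chloromethyl)-2-methoxybenzene
Conditions: SOCl2, CH2Cl2, 0 °C
Reagents that add atoms: thionyl chloride, ClS(Cl)=O
Why: Chlorodehydroxylation of an electron-rich benzylic alcohol via its chlorosulfite.

Step 16
Reactants: 21 (Z)-3-iodo-4-[(triethylsilyl)oxy]but-2-en-1-ol; 23 1-(benzyloxy)-4-(chloromethyl)-2-methoxybenzene
Product: 24 (Z)-{[4-(ArA-methoxy)-2-iodobut-2-en-1-yl]oxy}triethylsilane
Conditions: NaH, THF, 0 °C; 23, Bu4NI (cat.), 0 °C → rt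
Reagents that add atoms: none
Why: Williamson etherification of the allylic alkoxide with a reactive benzylic chloride; this installs ring A as the future tether on the oxygen that becomes the C3 arm.

Step 17
Reactants: 24 (Z)-{[4-(ArA-methoxy)-2-iodobut-2-en-1-yl]oxy}triethylsilane
Product: 25 2-[(2E)-4-(ArA-methoxy)-2-{[(triethylsilyl)oxy]methyl}but-2-en-1-yl]-4,4,5,5-tetramethyl-1,3,2-dioxaborolane (CH2B cis to CH2OCH2ArA)
Conditions: ICH2Bpin, Zn dust, THF, rt (gives IZnCH2Bpin); then 24, Pd(PPh3)4 (5 mol%), THF, rt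
Reagents that add atoms: 2-(iodomethyl)-4,4,5,5-tetramethyl-1,3,2-dioxaborolane, CC1(C)OB(CI)OC1(C)C
Why: Negishi coupling of a (borylmethyl)zinc reagent with an alkenyl iodide under zerovalent palladium catalysis, which proceeds with retention of alkene geometry and gives the allylboronate with its γ-substituent cis to CH2B.

Step 18
Reactants: 17 DBF–CHO; 25 2-[(2E)-4-(ArA-methoxy)-2-{[(triethylsilyl)oxy]methyl}but-2-en-1-yl]-4,4,5,5-tetramethyl-1,3,2-dioxaborolane
Product: 28 (3R,4R)-4-DBF-3-[(ArA-methoxy)methyl]-2-methylidenebutane-1,4-diol, via pinacol borate 26 (not isolated), via triethylsilyl ether 27 (not isolated)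
Conditions: (R)-TRIP [(R)-3,3′-bis(2,4,6-triisopropylphenyl)-1,1′-binaphthyl-2,2′-diyl hydrogen phosphate] (5 mol%), toluene, −30 °C; then MeOH, PPTS, 0 °C
Reagents that add atoms: none
Why: Chiral phosphoric acid-catalysed allylboration through a chair Zimmerman–Traxler transition state. The γ-substituent cis to CH2B is axial and gives the syn relationship (C2 OH and C3 arm, later 2,3-cis), and the acid, hydrogen-bonded to a boronate oxygen and the formyl hydrogen, selects the Re face of the aldehyde (C2 R). Methanolysis in the same flask cleaves the borate and the primary triethylsilyl ether, leaving the tert-butyldimethylsilyl and aryl triisopropylsilyl ethers.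

Step 19
Reactants: 28 (3R,4R)-4-DBF-3-[(ArA-methoxy)methyl]-2-methylidenebutane-1,4-diol
Product: 30 (2R,3R)-2-DBF-3-[(ArA-methoxy)methyl]-4-methylideneoxolane, via primary tosylate 29 (not isolated)
Conditions: NaH (2.2 equiv), THF, 0 °C; 1-(p-tolylsulfonyl)imidazole (1.05 equiv), 0 °C → rt
Reagents that add atoms: none
Why: One-pot cyclodehydration: the primary allylic alkoxide is sulfonylated selectively and the secondary alkoxide closes O1–C5 by 5-exo-tet displacement (SN2 and SN2′ give the same product). C2 is the nucleophile-bearing carbon and keeps its configuration, and no acid touches the benzylic ether.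

Step 20
Reactants: 30 (2R,3R)-2-DBF-3-[(ArA-methoxy)methyl]-4-methylideneoxolane
Product: 32 (4R,5R)-5-DBF-4-[(ArA-methoxy)methyl]oxolan-3-one (the 2,3-cis oxolan-4-one of the text numbering), via spiro-ozonide 31 (not isolated)
Conditions: O3, CH2Cl2, −78 °C (Sudan red end-point); PPh3, −78 °C → rt
Reagents that add atoms: ozone, [O-][O+]=O
Why: Ozonolysis of the 1,1-disubstituted alkene, which reacts far faster than the alkoxyarenes at −78 °C when an indicator dye marks the end-point. The neutral reductive work-up releases the β-alkoxy ketone without base, so C3 should not epimerise; the ketone is used at once.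

Step 21
Reactants: 32 (4R,5R)-5-DBF-4-[(ArA-methoxy)methyl]oxolan-3-one
Product: 33 (1S,2R,5R,6R)-2-ArA-6-DBF-3,7-dioxabicyclo[3.3.0]octan-1-ol (cis-fused, ArA exo; the epimer at C2 of the bicycle serves equally)
Conditions: hν (medium-pressure Hg lamp, Pyrex filter, λ > 290 nm), degassed benzene (0.01 M), rt
Reagents that add atoms: none
Why: Norrish–Yang photocyclisation: n,π* excitation of the C4 ketone gives an oxygen-centred radical that has no γ-hydrogen to take, because the γ atom is the ether oxygen. It therefore abstracts the δ-hydrogen of the ring-A benzyl ether by 1,6-transfer through a seven-membered transition state. The resulting 1,5-biradical (C4 ketyl and benzylic α-oxy radical) collapses by radical–radical coupling to form the C4–C(benzylic) bond and close a second five-membered ring. The closest known reaction type is the photocyclisation of β-(benzyloxy) ketones to 3-hydroxyoxolanes, which has been applied to 1-hydroxy-furofuran skeletons. The new quaternary centre is controlled by C3 alone: the three-atom tether from C3 can reach C4 only on its own face, and a trans-fused bicyclo[3.3.0] system is prohibitively strained, so the benzylic carbon arrives cis to the C3 arm and the hydroxyl is trans (C4 S of the target). The second new centre, the benzylic carbon, should favour the aryl group on the convex face, but it is erased in step 22. The step needs hydrogen transfer to outrun alpha-cleavage of the α-alkoxy ketone (Norrish type 1); the doubly activated benzylic, α-oxy C–H bond held close to the carbonyl secures this. It also needs C3 to stay intact, which the neutral, base-free solution should ensure.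

Step 22
Reactants: 33 (1S,2R,5R,6R)-2-ArA-6-DBF-3,7-dioxabicyclo[3.3.0]octan-1-ol
Product: 34 (3S,4R,5R)-5-DBF-3-[(4-hydroxy-3-methoxyphenyl)methyl]-4-(hydroxymethyl)oxolan-3-ol
Conditions: H2 (1 atm), Pd(OH)2/C, EtOAc–EtOH, rt, stopped after uptake of 2 equiv
Reagents that add atoms: none
Why: Catalytic hydrogenolysis: the aryl benzyl ether goes first, and the freed para-phenol makes the exo benzylic C–O bond of the strained bicycle the most labile benzylic ether, as in the known reductive opening of phenolic furofurans. The C2–O1 bond has no free para-phenol and lies on the concave face, and C2′–O1′ is flanked by the silylated ring C. No stereocentre is touched, and the configuration at the former benzylic carbon disappears.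

Step 23
Reactants: 34 (3S,4R,5R)-5-DBF-3-[(4-hydroxy-3-methoxyphenyl)methyl]-4-(hydroxymethyl)oxolan-3-ol
Product: 35 (3S,4R,5R)-3-[(4-hydroxy-3-methoxyphenyl)methyl]-4-(hydroxymethyl)-5-[(2R,3R)-2-(4-hydroxy-3-methoxyphenyl)-3-(hydroxymethyl)-7-methoxy-2,3-dihydro-1-benzofuran-5-yl]oxolan-3-ol (target)
Conditions: Bu4NF, THF, 0 °C → rt; aq. NH4Cl
Reagents that add atoms: none
Why: Fluoride cleavage of the aryl triisopropylsilyl and primary tert-butyldimethylsilyl ethers under non-acidic conditions that cannot ionise either cis benzylic ether.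

## Compound list

1 | 5-iodovanillin (4-hydroxy-3-iodo-5-methoxybenzaldehyde) | COc1cc(C=O)cc(I)c1O | starting material
2 | 4-(benzyloxy)-3-iodo-5-methoxybenzaldehyde | COc1cc(C=O)cc(I)c1OCc1ccccc1 | intermediate
3 | 2-[4-(benzyloxy)-3-iodo-5-methoxyphenyl]-1,3-dioxolane | COc1cc(C2OCCO2)cc(I)c1OCc1ccccc1 | intermediate
4 | ethyl 2-[2-(benzyloxy)-5-(1,3-dioxolan-2-yl)-3-methoxyphenyl]acetate | CCOC(=O)Cc1cc(C2OCCO2)cc(OC)c1OCc1ccccc1 | intermediate
5 | 2-[2-(benzyloxy)-5-(1,3-dioxolan-2-yl)-3-methoxyphenyl]acetic acid | OC(=O)Cc1cc(C2OCCO2)cc(OC)c1OCc1ccccc1 | intermediate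
6 | (S)-4-benzyloxazolidin-2-one | O=C1N[C@@H](Cc2ccccc2)CO1 | starting material
7 | 2-[2-(benzyloxy)-5-(1,3-dioxolan-2-yl)-3-methoxyphenyl]acetic pivalic anhydride | CC(C)(C)C(=O)OC(=O)Cc1cc(C2OCCO2)cc(OC)c1OCc1ccccc1 | intermediate (not isolated)
8 | (S)-4-benzyl-3-{2-[2-(benzyloxy)-5-(1,3-dioxolan-2-yl)-3-methoxyphenyl]acetyl}oxazolidin-2-one | O=C1OC[C@H](Cc2ccccc2)N1C(=O)Cc1cc(C2OCCO2)cc(OC)c1OCc1ccccc1 | intermediate
9 | vanillin (4-hydroxy-3-methoxybenzaldehyde) | COc1cc(C=O)ccc1O | starting material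
10 | 3-methoxy-4-[(triisopropylsilyl)oxy]benzaldehyde | COc1cc(C=O)ccc1O[Si](C(C)C)(C(C)C)C(C)C | intermediate
11 | (S)-4-benzyl-3-{(Z)-2-ArB-1-[(dibutylboranyl)oxy]ethenyl}oxazolidin-2-one (Z-boron enolate of 8) | CCCCB(CCCC)O/C(=C\c1cc(C2OCCO2)cc(OC)c1OCc1ccccc1)N1[C@@H](Cc2ccccc2)COC1=O | intermediate (not isolated)
12 | (S)-4-benzyl-3-[(2S,3S)-2-ArB-3-hydroxy-3-ArC-propanoyl]oxazolidin-2-one | O=C1OC[C@H](Cc2ccccc2)N1C(=O)[C@@H](c1cc(C2OCCO2)cc(OC)c1OCc1ccccc1)[C@H](O)c1ccc(O[Si](C(C)C)(C(C)C)C(C)C)c(OC)c1 | intermediate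
13 | (1S,2R)-2-ArB-1-ArC-propane-1,3-diol | OC[C@@H](c1cc(C2OCCO2)cc(OC)c1OCc1ccccc1)[C@H](O)c1ccc(O[Si](C(C)C)(C(C)C)C(C)C)c(OC)c1 | intermediate
14 | (1S,2R)-2-ArB-3-[(tert-butyldimethylsilyl)oxy]-1-ArC-propan-1-ol | CC(C)(C)[Si](C)(C)OC[C@@H](c1cc(C2OCCO2)cc(OC)c1OCc1ccccc1)[C@H](O)c1ccc(O[Si](C(C)C)(C(C)C)C(C)C)c(OC)c1 | intermediate
15 | (1S,2R)-3-[(tert-butyldimethylsilyl)oxy]-2-[5-(1,3-dioxolan-2-yl)-2-hydroxy-3-methoxyphenyl]-1-ArC-propan-1-ol | CC(C)(C)[Si](C)(C)OC[C@@H](c1cc(C2OCCO2)cc(OC)c1O)[C@H](O)c1ccc(O[Si](C(C)C)(C(C)C)C(C)C)c(OC)c1 | intermediate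
16 | 2-[(2R,3R)-3-{[(tert-butyldimethylsilyl)oxy]methyl}-7-methoxy-2-ArC-2,3-dihydro-1-benzofuran-5-yl]-1,3-dioxolane | O1CCOC1c1cc(OC)c2c(c1)[C@H](CO[Si](C)(C)C(C)(C)C)[C@H](c1ccc(O[Si](C(C)C)(C(C)C)C(C)C)c(OC)c1)O2 | intermediate
17 | (2R,3R)-3-{[(tert-butyldimethylsilyl)oxy]methyl}-7-methoxy-2-ArC-2,3-dihydro-1-benzofuran-5-carbaldehyde | O=Cc1cc(OC)c2c(c1)[C@H](CO[Si](C)(C)C(C)(C)C)[C@H](c1ccc(O[Si](C(C)C)(C(C)C)C(C)C)c(OC)c1)O2 | intermediate
18 | but-2-yne-1,4-diol | OCC#CCO | starting material
19 | 4-[(triethylsilyl)oxy]but-2-yn-1-ol | CC[Si](CC)(CC)OCC#CCO | intermediate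
20 | sodium 2,2-bis(2-methoxyethoxy)-3-{[(triethylsilyl)oxy]methyl}-2,5-dihydro-1,2-oxaluminol-2-uide (cyclic vinylalanate) | [Na+].COCCO[Al-]1(OCCOC)OCC=C1CO[Si](CC)(CC)CC | intermediate (not isolated)
21 | (Z)-3-iodo-4-[(triethylsilyl)oxy]but-2-en-1-ol | OC/C=C(\I)CO[Si](CC)(CC)CC | intermediate
22 | [4-(benzyloxy)-3-methoxyphenyl]methanol | COc1cc(CO)ccc1OCc1ccccc1 | starting material
23 | 1-(benzyloxy)-4-(chloromethyl)-2-methoxybenzene | COc1cc(CCl)ccc1OCc1ccccc1 | intermediate
24 | (Z)-{[4-(ArA-methoxy)-2-iodobut-2-en-1-yl]oxy}triethylsilane | COc1cc(COC/C=C(\I)CO[Si](CC)(CC)CC)ccc1OCc1ccccc1 | intermediate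
25 | 2-[(2E)-4-(ArA-methoxy)-2-{[(triethylsilyl)oxy]methyl}but-2-en-1-yl]-4,4,5,5-tetramethyl-1,3,2-dioxaborolane | COc1cc(COC/C=C(\CB2OC(C)(C)C(C)(C)O2)CO[Si](CC)(CC)CC)ccc1OCc1ccccc1 | intermediate
26 | 2-{[(1R,2R)-1-DBF-2-[(ArA-methoxy)methyl]-3-{[(triethylsilyl)oxy]methyl}but-3-en-1-yl]oxy}-4,4,5,5-tetramethyl-1,3,2-dioxaborolane | CC1(C)OB(O[C@@H](c3cc(OC)c4c(c3)[C@H](CO[Si](C)(C)C(C)(C)C)[C@H](c3ccc(O[Si](C(C)C)(C(C)C)C(C)C)c(OC)c3)O4)[C@H](C(=C)CO[Si](CC)(CC)CC)COCc2ccc(OCc3ccccc3)c(OC)c2)OC1(C)C | intermediate (not isolated)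
27 | (1R,2R)-1-DBF-2-[(ArA-methoxy)methyl]-3-{[(triethylsilyl)oxy]methyl}but-3-en-1-ol | O[C@@H](c3cc(OC)c4c(c3)[C@H](CO[Si](C)(C)C(C)(C)C)[C@H](c3ccc(O[Si](C(C)C)(C(C)C)C(C)C)c(OC)c3)O4)[C@H](C(=C)CO[Si](CC)(CC)CC)COCc1ccc(OCc2ccccc2)c(OC)c1 | intermediate (not isolated)
28 | (3R,4R)-4-DBF-3-[(ArA-methoxy)methyl]-2-methylidenebutane-1,4-diol | O[C@@H](c3cc(OC)c4c(c3)[C@H](CO[Si](C)(C)C(C)(C)C)[C@H](c3ccc(O[Si](C(C)C)(C(C)C)C(C)C)c(OC)c3)O4)[C@H](C(=C)CO)COCc1ccc(OCc2ccccc2)c(OC)c1 | intermediate
29 | (3R,4R)-4-DBF-4-hydroxy-3-[(ArA-methoxy)methyl]-2-methylidenebutyl 4-methylbenzenesulfonate | O[C@@H](c3cc(OC)c4c(c3)[C@H](CO[Si](C)(C)C(C)(C)C)[C@H](c3ccc(O[Si](C(C)C)(C(C)C)C(C)C)c(OC)c3)O4)[C@H](C(=C)COS(=O)(=O)c1ccc(C)cc1)COCc1ccc(OCc2ccccc2)c(OC)c1 | intermediate (not isolated)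
30 | (2R,3R)-2-DBF-3-[(ArA-methoxy)methyl]-4-methylideneoxolane | C=C1CO[C@@H](c3cc(OC)c4c(c3)[C@H](CO[Si](C)(C)C(C)(C)C)[C@H](c3ccc(O[Si](C(C)C)(C(C)C)C(C)C)c(OC)c3)O4)[C@H]1COCc1ccc(OCc2ccccc2)c(OC)c1 | intermediate
31 | secondary ozonide of 30: 8-DBF-9-[(ArA-methoxy)methyl]-1,2,4,7-tetraoxaspiro[4.4]nonane (C8 and C9 as in 30, spiro carbon unassigned) | C1OOC2(O1)CO[C@@H](c3cc(OC)c4c(c3)[C@H](CO[Si](C)(C)C(C)(C)C)[C@H](c3ccc(O[Si](C(C)C)(C(C)C)C(C)C)c(OC)c3)O4)[C@H]2COCc1ccc(OCc2ccccc2)c(OC)c1 | intermediate (not isolated)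
32 | (4R,5R)-5-DBF-4-[(ArA-methoxy)methyl]oxolan-3-one | O=C1CO[C@@H](c3cc(OC)c4c(c3)[C@H](CO[Si](C)(C)C(C)(C)C)[C@H](c3ccc(O[Si](C(C)C)(C(C)C)C(C)C)c(OC)c3)O4)[C@H]1COCc1ccc(OCc2ccccc2)c(OC)c1 | intermediate
33 | (1S,2R,5R,6R)-2-ArA-6-DBF-3,7-dioxabicyclo[3.3.0]octan-1-ol | O[C@]12CO[C@@H](c3cc(OC)c4c(c3)[C@H](CO[Si](C)(C)C(C)(C)C)[C@H](c3ccc(O[Si](C(C)C)(C(C)C)C(C)C)c(OC)c3)O4)[C@H]1CO[C@@H]2c1ccc(OCc2ccccc2)c(OC)c1 | intermediate
34 | (3S,4R,5R)-5-DBF-3-[(4-hydroxy-3-methoxyphenyl)methyl]-4-(hydroxymethyl)oxolan-3-ol | COc1cc(C[C@@]2(O)CO[C@@H](c3cc(OC)c4c(c3)[C@H](CO[Si](C)(C)C(C)(C)C)[C@H](c3ccc(O[Si](C(C)C)(C(C)C)C(C)C)c(OC)c3)O4)[C@H]2CO)ccc1O | intermediate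
35 | (3S,4R,5R)-3-[(4-hydroxy-3-methoxyphenyl)methyl]-4-(hydroxymethyl)-5-[(2R,3R)-2-(4-hydroxy-3-methoxyphenyl)-3-(hydroxymethyl)-7-methoxy-2,3-dihydro-1-benzofuran-5-yl]oxolan-3-ol | COc1cc(C[C@@]2(O)CO[C@@H](c3cc(OC)c4c(c3)[C@H](CO)[C@H](c3ccc(O)c(OC)c3)O4)[C@H]2CO)ccc1O | target

## Step count and risks

Total: 23 steps. Longest linear sequence: 17 steps (steps 1–5, 7–12, 18–23, from 5-iodovanillin). The allylboronate branch is five steps (13–17) and the ring-C aldehyde one step (6).

**Step 21 (key step).** The most likely failure is that alpha-cleavage of the excited ketone competes with hydrogen transfer, because the C4–C5 bond breaks to an oxygen-stabilised radical; the three alkoxyarenes also absorb part of the light and slow the reaction. A slow reaction also gives the cis ketone time to epimerise at C3, and the tether would then deliver the benzyl carbon to the wrong face relative to C2.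

The fallback gives up the tether and uses steric approach control with an oxygen electrophile instead of a carbon nucleophile. It sets out from alkene **30** and returns at **34**.
- Epoxidation of **30** with mCPBA (NaHCO3, CH2Cl2, 0 °C) should occur on the face opposite the cis C2 and C3 substituents and give the spiro-epoxide (3R,6R,7R)-6-DBF-7-[(ArA-methoxy)methyl]-1,5-dioxaspiro[2.4]heptane F1.
- Opening at the methylene carbon with 4-(benzyloxy)-3-methoxyphenylmagnesium bromide and CuI (monovalent copper, catalytic) in THF at −30 °C gives the tertiary alcohol (3S,4R,5R)-3-[(ArA)methyl]-4-[(ArA-methoxy)methyl]-5-DBF-oxolan-3-ol F2.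
- Hydrogenolysis over Pd(OH)2/C removes both O-benzyl groups and the now acyclic hydroxybenzyl ether on the C3 arm and delivers **34**.

**Step 22.** The most likely failure is loss of site selectivity: hydrogenolysis continuing at C2–O1 while that bond is still part of the strained bicycle, or opening of the dihydrobenzofuran at C2′–O1′, since all three are benzylic ethers of electron-rich arenes.

The fallback avoids any ring hydrogenolysis by bringing ring A in on a carbonyl group. It sets out from **30** and returns at **34**.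
- Dihydroxylation of **30** (OsO4 catalytic, NMO, acetone–H2O) from the open face gives the diol (3R,4R,5R)-5-DBF-3-(hydroxymethyl)-4-[(ArA-methoxy)methyl]oxolan-3-ol F3.
- Parikh–Doering oxidation of the primary hydroxyl gives the hydroxy aldehyde (3S,4R,5R)-5-DBF-3-hydroxy-4-[(ArA-methoxy)methyl]oxolane-3-carbaldehyde F4.
- Addition of 4-(benzyloxy)-3-methoxyphenylmagnesium bromide gives the diol (3S,4R,5R)-3-[(ArA)(hydroxy)methyl]-4-[(ArA-methoxy)methyl]-5-DBF-oxolan-3-ol F5 as either carbinol epimer.
- Hydrogen over Pd(OH)2/C then only has to remove two O-benzyl groups, an acyclic hydroxybenzyl ether and an acyclic para-hydroxybenzylic hydroxyl, none of them in a strained ring, to reach **34**.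

**Step 11.** The most likely failure is partial ionisation of the activated oxyphosphonium intermediate. The carbinol carbon is benzylic to a para-silyloxy arene, and SN1 leakage erodes the inversion and gives the trans ring.

The fallback forms C2′–C3′ instead of O1′–C2′, by carbenoid C–H insertion. It sets out from ester **4** and aldehyde **10** and returns at **16**.
- Hydrogenolysis of **4** (H2, Pd/C) gives ethyl 2-[5-(1,3-dioxolan-2-yl)-2-hydroxy-3-methoxyphenyl]acetate F6.
- NaBH4 reduction of **10** gives {3-methoxy-4-[(triisopropylsilyl)oxy]phenyl}methanol F7.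
- Mitsunobu etherification of F6 with F7 gives ethyl 2-[5-(1,3-dioxolan-2-yl)-3-methoxy-2-(ArC-methoxy)phenyl]acetate F8.
- Diazo transfer (p-acetamidobenzenesulfonyl azide, DBU) gives ethyl 2-diazo-2-[5-(1,3-dioxolan-2-yl)-3-methoxy-2-(ArC-methoxy)phenyl]acetate F9.
- Rh2(S-PTTL)4 (divalent rhodium; the enantiomeric catalyst if the sense requires) should insert into the benzylic ether C–H bond and give the cis ester ethyl (2R,3S)-5-(1,3-dioxolan-2-yl)-7-methoxy-2-ArC-2,3-dihydro-1-benzofuran-3-carboxylate F10.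
- Reduction with i-Bu2AlH at −78 °C gives [(2R,3R)-5-(1,3-dioxolan-2-yl)-7-methoxy-2-ArC-2,3-dihydro-1-benzofuran-3-yl]methanol F11, which is silylated with TBSCl to **16**.

**Step 18.** The most likely failure is low reactivity of the trisubstituted allylboronate together with weak facial control by the catalyst, which gets no help from the remote stereocentres of **17**. Erosion of the boronate geometry would add the anti isomers.

The fallback replaces catalyst control by auxiliary control and makes C2–C3 by an aldol reaction. It sets out from aldehyde **17** and alcohol **22**, returns at ketone **32**, and makes steps 19 and 20 unnecessary.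
- Oxa-Michael addition of **22** to methyl acrylate gives methyl 3-(ArA-methoxy)propanoate F12.
- Saponification gives 3-(ArA-methoxy)propanoic acid F13.
- Acylation of (R)-4-benzyloxazolidin-2-one as in step 5 gives (R)-4-benzyl-3-[3-(ArA-methoxy)propanoyl]oxazolidin-2-one F14.
- The Evans syn-aldol reaction of F14 with **17** (Bu2BOTf, i-Pr2NEt) gives (R)-4-benzyl-3-[(2R,3R)-3-DBF-3-hydroxy-2-[(ArA-methoxy)methyl]propanoyl]oxazolidin-2-one F15.
- LiOH–H2O2 gives (2R,3R)-3-DBF-3-hydroxy-2-[(ArA-methoxy)methyl]propanoic acid F16.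
- Isobutyl chloroformate and diazomethane give the diazoketone (3R,4R)-1-diazo-4-DBF-4-hydroxy-3-[(ArA-methoxy)methyl]butan-2-one F17.
- Rh2(OAc)4 (divalent rhodium) closes O1–C5 by intramolecular O–H insertion under neutral conditions to give **32**.

## Further compounds

F1 | step 21 | (3R,6R,7R)-6-DBF-7-[(ArA-methoxy)methyl]-1,5-dioxaspiro[2.4]heptane | C1O[C@@]12CO[C@@H](c3cc(OC)c4c(c3)[C@H](CO[Si](C)(C)C(C)(C)C)[C@H](c3ccc(O[Si](C(C)C)(C(C)C)C(C)C)c(OC)c3)O4)[C@H]2COCc1ccc(OCc2ccccc2)c(OC)c1
F2 | step 21 | (3S,4R,5R)-3-[(ArA)methyl]-4-[(ArA-methoxy)methyl]-5-DBF-oxolan-3-ol | COc1cc(C[C@@]2(O)CO[C@@H](c3cc(OC)c4c(c3)[C@H](CO[Si](C)(C)C(C)(C)C)[C@H](c3ccc(O[Si](C(C)C)(C(C)C)C(C)C)c(OC)c3)O4)[C@H]2COCc2ccc(OCc3ccccc3)c(OC)c2)ccc1OCc1ccccc1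
F3 | step 22 | (3R,4R,5R)-5-DBF-3-(hydroxymethyl)-4-[(ArA-methoxy)methyl]oxolan-3-ol | OC[C@@]1(O)CO[C@@H](c3cc(OC)c4c(c3)[C@H](CO[Si](C)(C)C(C)(C)C)[C@H](c3ccc(O[Si](C(C)C)(C(C)C)C(C)C)c(OC)c3)O4)[C@H]1COCc1ccc(OCc2ccccc2)c(OC)c1
F4 | step 22 | (3S,4R,5R)-5-DBF-3-hydroxy-4-[(ArA-methoxy)methyl]oxolane-3-carbaldehyde | O=C[C@@]1(O)CO[C@@H](c3cc(OC)c4c(c3)[C@H](CO[Si](C)(C)C(C)(C)C)[C@H](c3ccc(O[Si](C(C)C)(C(C)C)C(C)C)c(OC)c3)O4)[C@H]1COCc1ccc(OCc2ccccc2)c(OC)c1
F5 | step 22 | (3S,4R,5R)-3-[(ArA)(hydroxy)methyl]-4-[(ArA-methoxy)methyl]-5-DBF-oxolan-3-ol (either carbinol epimer) | COc1cc(C(O)[C@@]2(O)CO[C@@H](c3cc(OC)c4c(c3)[C@H](CO[Si](C)(C)C(C)(C)C)[C@H](c3ccc(O[Si](C(C)C)(C(C)C)C(C)C)c(OC)c3)O4)[C@H]2COCc2ccc(OCc3ccccc3)c(OC)c2)ccc1OCc1ccccc1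
F6 | step 11 | ethyl 2-[5-(1,3-dioxolan-2-yl)-2-hydroxy-3-methoxyphenyl]acetate | CCOC(=O)Cc1cc(C2OCCO2)cc(OC)c1O
F7 | step 11 | {3-methoxy-4-[(triisopropylsilyl)oxy]phenyl}methanol | COc1cc(CO)ccc1O[Si](C(C)C)(C(C)C)C(C)C
F8 | step 11 | ethyl 2-[5-(1,3-dioxolan-2-yl)-3-methoxy-2-(ArC-methoxy)phenyl]acetate | CCOC(=O)Cc1cc(C2OCCO2)cc(OC)c1OCc1ccc(O[Si](C(C)C)(C(C)C)C(C)C)c(OC)c1
F9 | step 11 | ethyl 2-diazo-2-[5-(1,3-dioxolan-2-yl)-3-methoxy-2-(ArC-methoxy)phenyl]acetate | CCOC(=O)C(=[N+]=[N-])c1cc(C2OCCO2)cc(OC)c1OCc1ccc(O[Si](C(C)C)(C(C)C)C(C)C)c(OC)c1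
F10 | step 11 | ethyl (2R,3S)-5-(1,3-dioxolan-2-yl)-7-methoxy-2-ArC-2,3-dihydro-1-benzofuran-3-carboxylate | CCOC(=O)[C@@H]1[C@H](c2ccc(O[Si](C(C)C)(C(C)C)C(C)C)c(OC)c2)Oc2c(OC)cc(C3OCCO3)cc12
F11 | step 11 | [(2R,3R)-5-(1,3-dioxolan-2-yl)-7-methoxy-2-ArC-2,3-dihydro-1-benzofuran-3-yl]methanol | OC[C@@H]1[C@H](c2ccc(O[Si](C(C)C)(C(C)C)C(C)C)c(OC)c2)Oc2c(OC)cc(C3OCCO3)cc12
F12 | step 18 | methyl 3-(ArA-methoxy)propanoate | COC(=O)CCOCc1ccc(OCc2ccccc2)c(OC)c1
F13 | step 18 | 3-(ArA-methoxy)propanoic acid | OC(=O)CCOCc1ccc(OCc2ccccc2)c(OC)c1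
F14 | step 18 | (R)-4-benzyl-3-[3-(ArA-methoxy)propanoyl]oxazolidin-2-one | O=C1OC[C@@H](Cc2ccccc2)N1C(=O)CCOCc1ccc(OCc2ccccc2)c(OC)c1
F15 | step 18 | (R)-4-benzyl-3-[(2R,3R)-3-DBF-3-hydroxy-2-[(ArA-methoxy)methyl]propanoyl]oxazolidin-2-one | O=C1OC[C@@H](Cc2ccccc2)N1C(=O)[C@H](COCc1ccc(OCc2ccccc2)c(OC)c1)[C@@H](O)c3cc(OC)c4c(c3)[C@H](CO[Si](C)(C)C(C)(C)C)[C@H](c3ccc(O[Si](C(C)C)(C(C)C)C(C)C)c(OC)c3)O4
F16 | step 18 | (2R,3R)-3-DBF-3-hydroxy-2-[(ArA-methoxy)methyl]propanoic acid | OC(=O)[C@H](COCc1ccc(OCc2ccccc2)c(OC)c1)[C@@H](O)c3cc(OC)c4c(c3)[C@H](CO[Si](C)(C)C(C)(C)C)[C@H](c3ccc(O[Si](C(C)C)(C(C)C)C(C)C)c(OC)c3)O4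
F17 | step 18 | (3R,4R)-1-diazo-4-DBF-4-hydroxy-3-[(ArA-methoxy)methyl]butan-2-one | [N-]=[N+]=CC(=O)[C@H](COCc1ccc(OCc2ccccc2)c(OC)c1)[C@@H](O)c3cc(OC)c4c(c3)[C@H](CO[Si](C)(C)C(C)(C)C)[C@H](c3ccc(O[Si](C(C)C)(C(C)C)C(C)C)c(OC)c3)O4
A1 | alternative 1 | 3-[(4-hydroxy-3-methoxyphenyl)methyl]-3-(triethylsilyloxy)cyclobutan-1-one | COc1cc(CC2(O[Si](CC)(CC)CC)CC(=O)C2)ccc1O
A2 | alternative 1 | 4-[(4-hydroxy-3-methoxyphenyl)methyl]-4-(triethylsilyloxy)oxolan-2-one | COc1cc(C[C@@]2(O[Si](CC)(CC)CC)COC(=O)C2)ccc1O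
A3 | alternative 2 | methyl 2-[5-bromo-3-methoxy-2-({3-methoxy-4-[(tert-butyldimethylsilyl)oxy]phenyl}methoxy)phenyl]-2-diazoacetate | COC(=O)C(=[N+]=[N-])c1cc(Br)cc(OC)c1OCc1ccc(O[Si](C)(C)C(C)(C)C)c(OC)c1
A4 | alternative 2 | methyl cis-5-bromo-7-methoxy-2-(3-methoxy-4-silyloxyphenyl)-2,3-dihydrobenzofuran-3-carboxylate | Brc1cc(OC)c2c(c1)[C@H](C(=O)OC)[C@H](c1ccc(O[Si](C)(C)C(C)(C)C)c(OC)c1)O2
A5 | alternative 3 | (1S)-1-(dihydrobenzofuranyl)-4-(ring-A aryl)but-2-yn-1-ol | COc1cc(CC#C[C@@H](O)c2cc(OC)c3c(c2)[C@H](CO[Si](C)(C)C(C)(C)C)[C@H](c2ccc(O[Si](C)(C)C(C)(C)C)c(OC)c2)O3)ccc1O[Si](C)(C)C(C)(C)C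
A6 | alternative 3 | 3-(ring-A benzyl)-4-(silylmethyl)-5-(dihydrobenzofuranyl)furan-2(5H)-one | COc1cc(CC2=C(C[Si](C)(C)OC(C)C)[C@H](c3cc(OC)c4c(c3)[C@H](CO[Si](C)(C)C(C)(C)C)[C@H](c3ccc(O[Si](C)(C)C(C)(C)C)c(OC)c3)O4)OC2=O)ccc1O[Si](C)(C)C(C)(C)C
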